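Numbering (bisabolane): ring C1–C6 with C7H2O on C1, C1=C2, the side chain on C4 (S) and OH on C6 (S, cis to the side chain). The chain is C8(=C9H2)–C10H2–C11H=C12H (E)–C13(OH)(CH3) (R)–C14H2O.
Hardest point: two stereochemical domains that cannot control each other (C4/C6 on the ring, remote C13) are tied by a skipped diene that isomerises easily, and only two of the four hydroxyls carry an ester.
Cuts: first the two isobutyrate C–O bonds. Then C8–C10, so that the whole C8–C12 diene falls apart into a ring alkyne (C8≡C9H) and a terminal alkene (C10=C11). Then, in the ring, C1–C7, C1=C2 and C4–C5.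
Forward: the cyclohexenone ring arises first from an acyclic enynal and tert-butyl acetoacetate ([3+3] Michael/aldol). C7 and the C6 hydroxyl follow, the chain is joined in one catalytic, by-product-free step on unprotected diols, and both esters go on last in one operation.
Stereochemistry: C4 from a diarylprolinol silyl ether catalyst, C6 from C4 (Luche reduction), C13 from (S)-2-methylglycidol, 11E from the key step.
Enabling feature: C8(=C9H2)–C10H2–C11H=C12H, set between the ring methine C4 and the fully substituted C13, is the exact branched retron of the ruthenium alkene–alkyne coupling. C13 bears no hydrogen, so the new double bond can only stop at C11=C12, and the trisubstituted ring alkene C1=C2 stays out.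

Key step: step 6

Remark: the SMILES is read as 4S,6S (cis), 13R, 11E. Compounds 1, 2, 4, 11, both enantiomers of the organocatalyst and [CpRu(MeCN)3]PF6 are taken as commercial.

Step 1
Reactants: 1 3-(trimethylsilyl)prop-2-ynal; 2 (triphenylphosphoranylidene)acetaldehyde
Product: 3 (2E)-5-(trimethylsilyl)pent-2-en-4-ynal
Conditions: 2 (1.0 equiv), CH2Cl2, 0 °C to rt
Reagents that add atoms: none
Why: Wittig olefination with the stabilised formyl ylide is E-selective and stops at the enal when one equivalent is used, while the silyl cap protects the alkyne terminus.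

Step 2
Reactants: 3 (2E)-5-(trimethylsilyl)pent-2-en-4-ynal; 4 tert-butyl 3-oxobutanoate
Product: 7 (5S)-5-[(trimethylsilyl)ethynyl]cyclohex-2-en-1-one, via Michael adduct 5 (not isolated), via cyclohexenone tert-butyl ester 6 (not isolated)
Conditions: (R)-2-{bis[3,5-bis(trifluoromethyl)phenyl](trimethylsilyloxy)methyl}pyrrolidine (10 mol %), toluene, rt; then p-TsOH·H2O (20 mol %), toluene, 80 °C
Reagents that add atoms: none
Why: Iminium-catalysed asymmetric Michael addition of the β-keto ester to the E-enal, in which the bulky group of the (R)-catalyst covers one face of the iminium ion so that C5 adds to the open face of C4 (4S) while the silyl cap keeps the nucleophile away from the alkyne terminus, is followed under acid by intramolecular aldol condensation (C1=C2) and loss of the tert-butyl ester as isobutene and carbon dioxide.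

Step 3
Reactants: 7 (5S)-5-[(trimethylsilyl)ethynyl]cyclohex-2-en-1-one
Product: 8 (5S)-2-(hydroxymethyl)-5-[(trimethylsilyl)ethynyl]cyclohex-2-en-1-one
Conditions: 37% aq. HCHO, DMAP (20 mol %), THF, rt
Reagents that add atoms: formaldehyde C=O
Why: Morita–Baylis–Hillman reaction in which DMAP adds reversibly to C2, the enolate carbon C1 takes up formaldehyde and DMAP leaves again, a hydroxymethylation well known for cyclohex-2-enones in aqueous THF that does not touch C4.

Step 4
Reactants: 8 (5S)-2-(hydroxymethyl)-5-[(trimethylsilyl)ethynyl]cyclohex-2-en-1-one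
Product: 10 (1S,5S)-5-ethynyl-2-(hydroxymethyl)cyclohex-2-en-1-ol, via silylated cis-diol 9 (not isolated)
Conditions: NaBH4, CeCl3·7H2O, MeOH, −78 to −20 °C; aqueous work-up; crude 9, K2CO3, MeOH, rt
Reagents that add atoms: none
Why: Luche reduction gives clean 1,2-attack with hydride entering axially on the face opposite to the C4 substituent, as in the reduction of carvone to cis-carveol, which sets 6S cis to the alkynyl group, and carbonate in methanol then cleaves only the alkynyl C–Si bond.

Step 5
Reactants: 11 (S)-2-methylglycidol
Product: 12 (2R)-2-methylpent-4-ene-1,2-diol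
Conditions: CH2=CHMgBr (2.5 equiv), CuI (10 mol %), THF, −30 to 0 °C; aq. NH4Cl
Reagents that add atoms: vinylmagnesium bromide C=C[Mg]Br
Why: Copper-catalysed opening of the 2,2-disubstituted epoxide by the vinyl Grignard reagent occurs at the unsubstituted CH2, so the C–O bond at the quaternary carbon is never broken and its configuration is kept (the descriptor changes from S to R only through the priority rules), and a Payne rearrangement of the alkoxide is degenerate and returns the same enantiomer.

Step 6
Reactants: 10 (1S,5S)-5-ethynyl-2-(hydroxymethyl)cyclohex-2-en-1-ol; 12 (2R)-2-methylpent-4-ene-1,2-diol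
Product: 13 (1S,5S)-5-[(4E,6R)-6,7-dihydroxy-6-methylhepta-1,4-dien-2-yl]-2-(hydroxymethyl)cyclohex-2-en-1-ol
Conditions: [CpRu(MeCN)3]PF6 (10 mol %), 12 (1.3 equiv), acetone, rt
Reagents that add atoms: none
Why: The CpRu cation binds the terminal alkyne of 10 and the monosubstituted alkene of 12, oxidative cyclisation gives a ruthenacyclopentene that holds the new C8–C10 bond, and β-hydride elimination of a C12–H followed by reductive elimination onto C9 releases the 1,4-diene as a pure isomerising addition. The closest known reaction type is the ruthenium-catalysed intermolecular alkene–alkyne coupling (formal Alder-ene reaction) of terminal alkynes with terminal alkenes, which is routinely run on free alcohols. No ring is closed and no stereocentre is formed, C4, C6 and C13 are spectators, and the only new stereo-element, the C11=C12 geometry, should come out E because C10 and C13 lie anti in the conformer that undergoes syn β-hydride elimination. The step needs bond formation at the substituted alkyne carbon C8 (branched, exo-methylene) and not at C9 (linear), which is the normal preference of terminal alkynes as long as the propargylic carbon is not quaternary, and C4 is a methine. It also needs chemoselectivity for the monosubstituted alkene, which is secured because the ring alkene C1=C2 is trisubstituted and the product alkenes are 1,1- and 1,2-disubstituted and do not compete for the metal. Because C13 carries no hydrogen the hydride can only come from C12, so the diene stays skipped.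

Step 7
Reactants: 13 (1S,5S)-5-[(4E,6R)-6,7-dihydroxy-6-methylhepta-1,4-dien-2-yl]-2-(hydroxymethyl)cyclohex-2-en-1-ol
Product: 14 (2R,3E)-2-hydroxy-6-{(1S,5S)-5-hydroxy-4-[(isobutyryloxy)methyl]cyclohex-3-en-1-yl}-2-methylhepta-3,6-dien-1-yl 2-methylpropanoate (target)
Conditions: i-PrCOCl (2.1 equiv), 2,4,6-collidine, CH2Cl2–THF, −78 to −30 °C
Reagents that add atoms: isobutyryl chloride CC(C)C(=O)Cl
Why: Kinetically controlled esterification with a branched acid chloride and a weak hindered base at low temperature acylates primary hydroxyls much faster than the secondary allylic C6–OH and not at all the tertiary C13–OH, so both isobutyrates are placed in one operation without touching a stereocentre.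

Compound list
1 | 3-(trimethylsilyl)prop-2-ynal | C[Si](C)(C)C#CC=O | starting material
2 | (triphenylphosphoranylidene)acetaldehyde | O=CC=P(c1ccccc1)(c1ccccc1)c1ccccc1 | starting material
3 | (2E)-5-(trimethylsilyl)pent-2-en-4-ynal | C[Si](C)(C)C#C/C=C/C=O | intermediate
4 | tert-butyl 3-oxobutanoate | CC(=O)CC(=O)OC(C)(C)C | starting material
5 | tert-butyl (3S)-2-acetyl-5-oxo-3-[(trimethylsilyl)ethynyl]pentanoate (C2 epimers) | C[Si](C)(C)C#C[C@H](C(C(C)=O)C(=O)OC(C)(C)C)CC=O | intermediate
6 | tert-butyl (6S)-2-oxo-6-[(trimethylsilyl)ethynyl]cyclohex-3-ene-1-carboxylate (C1 epimers) | C[Si](C)(C)C#C[C@H]1CC=CC(=O)C1C(=O)OC(C)(C)C | intermediate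
7 | (5S)-5-[(trimethylsilyl)ethynyl]cyclohex-2-en-1-one | C[Si](C)(C)C#C[C@H]1CC=CC(=O)C1 | intermediate
8 | (5S)-2-(hydroxymethyl)-5-[(trimethylsilyl)ethynyl]cyclohex-2-en-1-one | C[Si](C)(C)C#C[C@H]1CC=C(CO)C(=O)C1 | intermediate
9 | (1S,5S)-2-(hydroxymethyl)-5-[(trimethylsilyl)ethynyl]cyclohex-2-en-1-ol | C[Si](C)(C)C#C[C@H]1CC=C(CO)[C@@H](O)C1 | intermediate
10 | (1S,5S)-5-ethynyl-2-(hydroxymethyl)cyclohex-2-en-1-ol | C#C[C@H]1CC=C(CO)[C@@H](O)C1 | intermediate
11 | (S)-2-methylglycidol, [(2S)-2-methyloxiran-2-yl]methanol | C[C@]1(CO)CO1 | starting material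
12 | (2R)-2-methylpent-4-ene-1,2-diol | C=CC[C@@](C)(O)CO | intermediate
13 | (1S,5S)-5-[(4E,6R)-6,7-dihydroxy-6-methylhepta-1,4-dien-2-yl]-2-(hydroxymethyl)cyclohex-2-en-1-ol | C=C(C/C=C/[C@@](C)(O)CO)[C@H]1CC=C(CO)[C@@H](O)C1 | intermediate
14 | (2R,3E)-2-hydroxy-6-{(1S,5S)-5-hydroxy-4-[(isobutyryloxy)methyl]cyclohex-3-en-1-yl}-2-methylhepta-3,6-dien-1-yl 2-methylpropanoate | C=C(C/C=C/[C@@](C)(O)COC(=O)C(C)C)[C@H]1CC=C(COC(=O)C(C)C)[C@@H](O)C1 | target

Total step count: 7. Longest linear sequence: 6 (steps 1, 2, 3, 4, 6, 7).

Steps most likely to fail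

Step 6. Branching at the propargylic carbon C4 may push the bond formation towards the unsubstituted alkyne carbon (linear diene), and the chelating diols may slow the catalyst.
The fallback sets out from 10 and comes back at 13. It fixes the regiochemistry at C8 before the chain is joined.
- Compound 10 is masked with 2,2-dimethoxypropane and PPTS as the isopropylidene acetal of 10 F1.
- Nickel-catalysed α-selective hydroalumination (DIBAL-H, Ni(dppp)Cl2, THF) with in situ borylation by methoxy pinacolborane gives the internal alkenyl pinacolboronate F2.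
- The C10–C14 unit is made from acrolein. Wittig olefination with ethyl 2-(triphenylphosphoranylidene)propanoate gives ethyl (2E)-2-methylpenta-2,4-dienoate F3, DIBAL-H reduction gives (2E)-2-methylpenta-2,4-dien-1-ol F4, and Sharpless epoxidation with L-(+)-diethyl tartrate gives [(2S,3S)-3-ethenyl-2-methyloxiran-2-yl]methanol F5.
- Palladium(0)-catalysed coupling of F2 with F5 through the π-allyl complex, with bond formation at the terminal carbon C10, should give the isopropylidene acetal of 13 F6. This carries the E C11=C12 bond and an untouched C13–O bond.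
- Aqueous acetic acid then frees 13.

Step 2. The enynal may oligomerise or suffer 1,2- or 1,6-attack on the secondary amine, and the slim alkynyl group may allow poor facial discrimination.
The fallback sets out from 3 and 4 and comes back at 10. It moves the source of chirality from asymmetric catalysis to an enzymatic kinetic resolution.
- The Michael addition is run with a catalytic achiral base (Et3N), and the acid treatment of step 2 gives racemic 5-[(trimethylsilyl)ethynyl]cyclohex-2-en-1-one F7.
- The conditions of steps 3 and 4 give racemic 2-(hydroxymethyl)-5-[(trimethylsilyl)ethynyl]cyclohex-2-en-1-one F8 and racemic cis-5-ethynyl-2-(hydroxymethyl)cyclohex-2-en-1-ol F9.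
- A lipase (immobilised Candida antarctica lipase B, vinyl acetate, MTBE) should acetylate the primary hydroxyl of both enantiomers. By the usual empirical preference of lipases for secondary alcohols, it should acetylate the secondary hydroxyl only of the (1R,5R) enantiomer.
- The [(4S,6S)-4-ethynyl-6-hydroxycyclohex-1-en-1-yl]methyl acetate F10 is separated from the [(4R,6R)-6-acetoxy-4-ethynylcyclohex-1-en-1-yl]methyl acetate F11.
- Methanolysis of F10 (K2CO3, MeOH) returns 10.

Step 7. Acylation may spill over to the C6 hydroxyl before the hindered C14 hydroxyl is consumed, or an acyl group may migrate within the C6/C7 1,3-diol.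
The fallback sets out from 10 and 12 and comes back at 14. The site selection is solved on the fragments, where one primary hydroxyl stands against only one secondary or one tertiary hydroxyl.
- Compound 10 gives [(4S,6S)-4-ethynyl-6-hydroxycyclohex-1-en-1-yl]methyl 2-methylpropanoate F12.
- Compound 12 gives (2R)-2-hydroxy-2-methylpent-4-en-1-yl 2-methylpropanoate F13.
- The ruthenium coupling under the conditions of step 6 then joins F12 and F13 directly to 14 as the last step.

Further compounds
F1 | step 6 | isopropylidene acetal of 10 | C#C[C@H]1CC=C2COC(C)(C)O[C@H]2C1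
F2 | step 6 | internal alkenyl pinacolboronate of F1 | C=C(B3OC(C)(C)C(C)(C)O3)[C@H]1CC=C2COC(C)(C)O[C@H]2C1
F3 | step 6 | ethyl (2E)-2-methylpenta-2,4-dienoate | C=C/C=C(\C)C(=O)OCC
F4 | step 6 | (2E)-2-methylpenta-2,4-dien-1-ol | C=C/C=C(\C)CO
F5 | step 6 | [(2S,3S)-3-ethenyl-2-methyloxiran-2-yl]methanol | C=C[C@@H]1O[C@@]1(C)CO
F6 | step 6 | isopropylidene acetal of 13 | C=C(C/C=C/[C@@](C)(O)CO)[C@H]1CC=C2COC(C)(C)O[C@H]2C1
F7 | step 2 | racemic 5-[(trimethylsilyl)ethynyl]cyclohex-2-en-1-one | C[Si](C)(C)C#CC1CC=CC(=O)C1
F8 | step 2 | racemic 2-(hydroxymethyl)-5-[(trimethylsilyl)ethynyl]cyclohex-2-en-1-one | C[Si](C)(C)C#CC1CC=C(CO)C(=O)C1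
F9 | step 2 | racemic cis-5-ethynyl-2-(hydroxymethyl)cyclohex-2-en-1-ol (both enantiomers) | C#C[C@H]1CC=C(CO)[C@@H](O)C1.C#C[C@@H]1CC=C(CO)[C@H](O)C1
F10 | step 2 | [(4S,6S)-4-ethynyl-6-hydroxycyclohex-1-en-1-yl]methyl acetate | C#C[C@H]1CC=C(COC(C)=O)[C@@H](O)C1
F11 | step 2 | [(4R,6R)-6-acetoxy-4-ethynylcyclohex-1-en-1-yl]methyl acetate | C#C[C@@H]1CC=C(COC(C)=O)[C@H](OC(C)=O)C1
F12 | step 7 | [(4S,6S)-4-ethynyl-6-hydroxycyclohex-1-en-1-yl]methyl 2-methylpropanoate | C#C[C@H]1CC=C(COC(=O)C(C)C)[C@@H](O)C1
F13 | step 7 | (2R)-2-hydroxy-2-methylpent-4-en-1-yl 2-methylpropanoate | C=CC[C@@](C)(O)COC(=O)C(C)C
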